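**Plan**

1. Numbering: C1 is the carboxyl carbon, C3–C6 are the ring carbons, C7–C14 the chain, with phenyl on C14. Retrosynthetic cuts, in order: C1 acid back to a silyl-protected alcohol; C9=C10 (Julia–Kocienski, C1–C9 peroxide aldehyde plus C10–C14 sulfone); the two C–H bonds at C4/C5; the C3–O and C6–O bonds; the C4–C5 bond of the resulting diene (Negishi coupling); C12–C13 (conjugate vinylation of crotonaldehyde).
2. Enabling feature: the O–O unit of the 1,2-dioxane spans C3 and C6, the 1,4-related ends of the C3–C4–C5–C6 unit that also carries both ring methyls. The ring is therefore the reduced [4+2] adduct of O2 with a C3=C4–C5=C6 diene whose outside groups C2 and C7 become the two cis arms.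
3. Forward: a C5–C9 alkenyl iodide and a C1–C4 alkyne are joined to the (3E,5E)-diene. The only ring closes in step 6 as a 3,6-dihydro-1,2-dioxine, C4=C5 is then saturated, the C10–C14 chain is attached at C9, and C1 is oxidised last.
4. Stereochemistry: C8 comes from (S)-3-bromo-2-methylpropan-1-ol. C3/C6 are cis through suprafacial addition to the E,E-diene, and the (3S,6R) adduct is separated from its (3R,6S) diastereomer, C8 being the internal handle. C4 comes from diimide delivery opposite the two arms, C12 from iminium catalysis, 9E from the olefination and 13E from the styrylborate.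
5. Protecting groups: C9 carries the acid-labile TBS ether and C1 the sturdier TBDPS ether, so that C9 is unmasked first and C1 stays masked through the olefination.

Key step: step 6

Remark: names keep the C1–C14 numbering above; where a CIP letter at an untouched centre differs from the target (C6 in 15, C8 at the bromide stage) only the substituent ranking has changed. Assumption: the iminium of the (2S,5S)-imidazolidinone is attacked at the Re face of the enal β-carbon, so the (2R,5R) catalyst is specified for (S)-C12.

**Route**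

Step 1
Reactants: 1 (S)-3-bromo-2-methylpropan-1-ol
Product: 2 (S)-(3-bromo-2-methylpropoxy)(tert-butyl)dimethylsilane
Conditions: TBSCl, imidazole, CH2Cl2, 0 °C to rt
Reagents that add atoms: tert-butyldimethylsilyl chloride (TBSCl), CC(C)(C)[Si](C)(C)Cl
Why: Imidazole-promoted silylation of a primary alcohol leaves the stereocentre untouched and blocks oxetane formation under the basic conditions of the next step.

Step 2
Reactants: 2 (S)-(3-bromo-2-methylpropoxy)(tert-butyl)dimethylsilane
Product: 3 (R)-tert-butyldimethyl[(2-methylpent-4-yn-1-yl)oxy]silane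
Conditions: LiC≡CH·H2NCH2CH2NH2, DMSO, 5 °C to rt
Reagents that add atoms: lithium acetylide–ethylenediamine complex, [Li]C#C.NCCN
Why: SN2 alkylation of lithium acetylide by the primary bromide in DMSO installs C5 and C6 without touching the stereocentre.

Step 3
Reactants: 3 (R)-tert-butyldimethyl[(2-methylpent-4-yn-1-yl)oxy]silane
Product: 5 (R,E)-tert-butyl[(5-iodo-2,4-dimethylpent-4-en-1-yl)oxy]dimethylsilane, via alkenyldimethylalane 4 (not isolated)
Conditions: AlMe3, Cp2ZrCl2 (cat.), CH2Cl2, 0 °C to rt; then I2, THF, −30 to 0 °C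
Reagents that add atoms: trimethylaluminium (AlMe3), C[Al](C)C; iodine, II
Why: Negishi zirconium-catalysed carboalumination adds methyl and aluminium syn across the terminal alkyne with methyl on C6, and iodinolysis with retention should give the (E)-iodide.

Step 4
Reactants: 6 pent-3-yn-1-ol
Product: 7 tert-butyl(pent-3-yn-1-yloxy)diphenylsilane
Conditions: TBDPSCl, imidazole, CH2Cl2, rt
Reagents that add atoms: tert-butyldiphenylsilyl chloride (TBDPSCl), CC(C)(C)[Si](Cl)(c1ccccc1)c1ccccc1
Why: Routine silylation gives a C1 ether chosen to outlast the acid that later removes the C9 TBS ether.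

Step 5
Reactants: 7 tert-butyl(pent-3-yn-1-yloxy)diphenylsilane; 5 (R,E)-tert-butyl[(5-iodo-2,4-dimethylpent-4-en-1-yl)oxy]dimethylsilane
Product: 10 (3E,5E,8R)-1-(tert-butyldiphenylsilyloxy)-9-(tert-butyldimethylsilyloxy)-4,6,8-trimethylnona-3,5-diene, via alkenylzirconocene chloride 8 (not isolated), via alkenylzinc chloride 9 (not isolated)
Conditions: Cp2Zr(H)Cl (excess), THF, 50 °C; then ZnCl2, THF, 0 °C; then 5, Pd(PPh3)4 (5 mol %), rt
Reagents that add atoms: none
Why: Hydrozirconation adds H–Zr syn to the internal alkyne and, with excess reagent and warming, should settle zirconium on the methyl-bearing C4; transmetalation to zinc and Negishi cross-coupling under zerovalent palladium catalysis proceed with retention at both alkenyl carbons to give the (3E,5E)-diene.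

Step 6
Reactants: 10 (3E,5E,8R)-1-(tert-butyldiphenylsilyloxy)-9-(tert-butyldimethylsilyloxy)-4,6,8-trimethylnona-3,5-diene; 11 dioxygen
Product: 12 (3S,6R,8R)-1-(tert-butyldiphenylsilyloxy)-9-(tert-butyldimethylsilyloxy)-3,6-epidioxy-4,6,8-trimethylnon-4-ene
Conditions: O2 (1 atm), 5,10,15,20-tetraphenylporphyrin (cat.), white-light irradiation, CH2Cl2, −30 °C; chromatographic separation of the two cis adducts
Reagents that add atoms: dioxygen 11, O=O
Why: Sensitised singlet oxygen adds to the cisoid conformer of the C3=C4–C5=C6 diene in a concerted, suprafacial [4+2] cycloaddition, the closest known reaction type being the photooxygenation of acyclic (E,E)-1,3-dienes to 3,6-dihydro-1,2-dioxines. The six-membered ring closes in this intermolecular [4+2] mode, with the C3–O and C6–O bonds formed together and the alkene moved to C4=C5. C3 and C6 are set relative to each other by the (3E,5E) geometry, because C2 and C7 are the outside groups of the cisoid diene and must end up cis on the ring. Remote C8 cannot steer the facial choice, so 12 should form alongside a like amount of its (3R,6S,8R) diastereomer, and C8 serves as the handle that makes the two separable. The selectivity the step needs is cycloaddition over ene hydroperoxidation at the allylic methyl and methylene hydrogens; the C4 methyl helps, since its 1,3-allylic clash with the inside C6 methyl disfavours the transoid conformer, and the reaction is run cold and stopped once the diene is consumed.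

Step 7
Reactants: 12 (3S,6R,8R)-1-(tert-butyldiphenylsilyloxy)-9-(tert-butyldimethylsilyloxy)-3,6-epidioxy-4,6,8-trimethylnon-4-ene
Product: 13 (3S,4S,6R,8R)-1-(tert-butyldiphenylsilyloxy)-9-(tert-butyldimethylsilyloxy)-3,6-epidioxy-4,6,8-trimethylnonane
Conditions: KO2C–N=N–CO2K (large excess, in portions), AcOH (slow addition), CH2Cl2, 0 °C to rt
Reagents that add atoms: none
Why: Diimide reduction transfers two hydrogens syn to C4=C5 without touching the O–O bond, and delivery to the ring face opposite the two cis arms (the face carrying only C3–H and the C6 methyl) should place the C4 methyl cis to both arms (4S).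

Step 8
Reactants: 13 (3S,4S,6R,8R)-1-(tert-butyldiphenylsilyloxy)-9-(tert-butyldimethylsilyloxy)-3,6-epidioxy-4,6,8-trimethylnonane
Product: 14 (3S,4S,6R,8R)-1-(tert-butyldiphenylsilyloxy)-3,6-epidioxy-4,6,8-trimethylnonan-9-ol
Conditions: (1S)-(+)-camphor-10-sulfonic acid (cat.), MeOH/CH2Cl2 1:1, 0 °C
Reagents that add atoms: none
Why: Acid-catalysed methanolysis cleaves a primary TBS ether far faster than a TBDPS ether (selective desilylation), and the dialkyl peroxide tolerates mild acid.

Step 9
Reactants: 14 (3S,4S,6R,8R)-1-(tert-butyldiphenylsilyloxy)-3,6-epidioxy-4,6,8-trimethylnonan-9-ol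
Product: 15 (3S,4S,6S,8R)-1-(tert-butyldiphenylsilyloxy)-3,6-epidioxy-4,6,8-trimethyl-9-oxononane
Conditions: Dess–Martin periodinane, NaHCO3, CH2Cl2, 0 °C to rt; used crude
Reagents that add atoms: none
Why: Dess–Martin oxidation under buffered, non-basic conditions should give the α-branched aldehyde without epimerising C8 or disturbing the peroxide.

Step 10
Reactants: 16 (E)-but-2-enal; 17 potassium trifluoro[(E)-2-phenylethenyl]borate
Product: 19 (S,E)-3-methyl-5-phenylpent-4-en-1-ol, via (S,E)-3-methyl-5-phenylpent-4-enal 18 (not isolated)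
Conditions: (2R,5R)-5-benzyl-2-tert-butyl-3-methylimidazolidin-4-one hydrochloride (20 mol %), HF (aq., 1 equiv), DME, −20 °C; then NaBH4, EtOH, 0 °C
Reagents that add atoms: none
Why: Iminium-catalysed conjugate vinylation of the enal by the alkenyltrifluoroborate (HF trapping the BF3 released) sets C12, since the (2R,5R) catalyst shields the Re face of the β-carbon and the styryl group enters from the Si face to give the (S)-aldehyde, which is reduced in the same flask; the 13E geometry is carried in by the borate.

Step 11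
Reactants: 19 (S,E)-3-methyl-5-phenylpent-4-en-1-ol
Product: 20 5-{[(S,E)-3-methyl-5-phenylpent-4-en-1-yl]sulfanyl}-1-phenyl-1H-tetrazole
Conditions: 1-phenyl-1H-tetrazole-5-thiol, PPh3, diisopropyl azodicarboxylate, THF, 0 °C to rt
Reagents that add atoms: 1-phenyl-1H-tetrazole-5-thiol, Sc1nnnn1-c1ccccc1
Why: Mitsunobu reaction of the primary alcohol with the acidic tetrazole thiol gives the sulfide and involves no stereocentre.

Step 12
Reactants: 20 5-{[(S,E)-3-methyl-5-phenylpent-4-en-1-yl]sulfanyl}-1-phenyl-1H-tetrazole
Product: 21 5-{[(S,E)-3-methyl-5-phenylpent-4-en-1-yl]sulfonyl}-1-phenyl-1H-tetrazole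
Conditions: H2O2 (30 % aq.), (NH4)6Mo7O24·4H2O (cat.), EtOH, 0 °C to rt
Reagents that add atoms: hydrogen peroxide, OO
Why: Molybdate-catalysed peroxide oxidation takes the sulfide to the sulfone chemoselectively and should leave the styrene untouched.

Step 13
Reactants: 21 5-{[(S,E)-3-methyl-5-phenylpent-4-en-1-yl]sulfonyl}-1-phenyl-1H-tetrazole; 15 (3S,4S,6S,8R)-1-(tert-butyldiphenylsilyloxy)-3,6-epidioxy-4,6,8-trimethyl-9-oxononane
Product: 23 (3S,4S,6R,8R,9E,12S,13E)-1-(tert-butyldiphenylsilyloxy)-3,6-epidioxy-4,6,8,12-tetramethyl-14-phenyltetradeca-9,13-diene, via potassiated sulfone 22 (not isolated)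
Conditions: 21, KN(SiMe3)2, DME, −60 °C; then 15, −60 °C to rt
Reagents that add atoms: none
Why: In the Julia–Kocienski olefination the metalated phenyltetrazolyl sulfone adds to the aldehyde and Smiles rearrangement with loss of SO2 and the tetrazolone gives the alkene, the potassium counter-ion in DME and the α-branched aldehyde favouring 9E, while low temperature and aldehyde-last addition protect C8 and the peroxide.

Step 14
Reactants: 23 (3S,4S,6R,8R,9E,12S,13E)-1-(tert-butyldiphenylsilyloxy)-3,6-epidioxy-4,6,8,12-tetramethyl-14-phenyltetradeca-9,13-diene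
Product: 24 (3S,4S,6R,8R,9E,12S,13E)-3,6-epidioxy-4,6,8,12-tetramethyl-14-phenyltetradeca-9,13-dien-1-ol
Conditions: Bu4NF, AcOH, THF, 0 °C to rt
Reagents that add atoms: none
Why: Fluoride-mediated desilylation frees C1–OH, and the acetic acid buffer keeps the medium from becoming basic enough to fragment the peroxide at C3–H.

Step 15
Reactants: 24 (3S,4S,6R,8R,9E,12S,13E)-3,6-epidioxy-4,6,8,12-tetramethyl-14-phenyltetradeca-9,13-dien-1-ol
Product: 26 (3S,4S,6R,8R,9E,12S,13E)-3,6-epidioxy-4,6,8,12-tetramethyl-14-phenyltetradeca-9,13-dienoic acid, via C1 aldehyde 25 (not isolated)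
Conditions: 2,2,6,6-tetramethylpiperidin-1-oxyl (cat.), PhI(OAc)2, MeCN/H2O (pH 7 phosphate buffer), rt
Reagents that add atoms: water, O
Why: Oxoammonium-mediated oxidation takes the primary alcohol through the aldehyde hydrate to the acid under near-neutral conditions that should spare both alkenes, the peroxide and every stereocentre.

**Compound list**

1 | (S)-3-bromo-2-methylpropan-1-ol | OC[C@H](C)CBr | starting material
2 | (S)-(3-bromo-2-methylpropoxy)(tert-butyl)dimethylsilane | CC(C)(C)[Si](C)(C)OC[C@H](C)CBr | intermediate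
3 | (R)-tert-butyldimethyl[(2-methylpent-4-yn-1-yl)oxy]silane | CC(C)(C)[Si](C)(C)OC[C@H](C)CC#C | intermediate
4 | [(1E,4R)-5-(tert-butyldimethylsilyloxy)-2,4-dimethylpent-1-en-1-yl]dimethylalane (not isolated) | C[Al](C)/C=C(\C)C[C@@H](C)CO[Si](C)(C)C(C)(C)C | intermediate
5 | (R,E)-tert-butyl[(5-iodo-2,4-dimethylpent-4-en-1-yl)oxy]dimethylsilane | I/C=C(\C)C[C@@H](C)CO[Si](C)(C)C(C)(C)C | intermediate
6 | pent-3-yn-1-ol | CC#CCCO | starting material
7 | tert-butyl(pent-3-yn-1-yloxy)diphenylsilane | CC#CCCO[Si](c1ccccc1)(c1ccccc1)C(C)(C)C | intermediate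
8 | chloro[(E)-5-(tert-butyldiphenylsilyloxy)pent-2-en-2-yl]bis(cyclopentadienyl)zirconium (not isolated) | C/C(=C\CCO[Si](c1ccccc1)(c1ccccc1)C(C)(C)C)[Zr](Cl)(C1C=CC=C1)C1C=CC=C1 | intermediate
9 | chloro[(E)-5-(tert-butyldiphenylsilyloxy)pent-2-en-2-yl]zinc (not isolated) | C/C(=C\CCO[Si](c1ccccc1)(c1ccccc1)C(C)(C)C)[Zn]Cl | intermediate
10 | (3E,5E,8R)-1-(tert-butyldiphenylsilyloxy)-9-(tert-butyldimethylsilyloxy)-4,6,8-trimethylnona-3,5-diene | CC(C)(C)[Si](c1ccccc1)(c1ccccc1)OCC/C=C(\C)/C=C(\C)C[C@@H](C)CO[Si](C)(C)C(C)(C)C | intermediate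
11 | dioxygen | O=O | starting material
12 | (3S,6R,8R)-1-(tert-butyldiphenylsilyloxy)-9-(tert-butyldimethylsilyloxy)-3,6-epidioxy-4,6,8-trimethylnon-4-ene (cis-3,6-disubstituted 4,6-dimethyl-3,6-dihydro-1,2-dioxine) | CC(C)(C)[Si](C)(C)OC[C@H](C)C[C@]1(C)C=C(C)[C@H](CCO[Si](c2ccccc2)(c2ccccc2)C(C)(C)C)OO1 | intermediate
13 | (3S,4S,6R,8R)-1-(tert-butyldiphenylsilyloxy)-9-(tert-butyldimethylsilyloxy)-3,6-epidioxy-4,6,8-trimethylnonane (1,2-dioxane; C3 arm, C4 methyl and C6 arm all cis) | CC(C)(C)[Si](C)(C)OC[C@H](C)C[C@]1(C)C[C@H](C)[C@H](CCO[Si](c2ccccc2)(c2ccccc2)C(C)(C)C)OO1 | intermediate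
14 | (3S,4S,6R,8R)-1-(tert-butyldiphenylsilyloxy)-3,6-epidioxy-4,6,8-trimethylnonan-9-ol | OC[C@H](C)C[C@]1(C)C[C@H](C)[C@H](CCO[Si](c2ccccc2)(c2ccccc2)C(C)(C)C)OO1 | intermediate
15 | (3S,4S,6S,8R)-1-(tert-butyldiphenylsilyloxy)-3,6-epidioxy-4,6,8-trimethyl-9-oxononane (same geometry as 14; C6 reads S because the C7 branch now outranks C5) | O=C[C@H](C)C[C@]1(C)C[C@H](C)[C@H](CCO[Si](c2ccccc2)(c2ccccc2)C(C)(C)C)OO1 | intermediate
16 | (E)-but-2-enal (crotonaldehyde) | C/C=C/C=O | starting material
17 | potassium trifluoro[(E)-2-phenylethenyl]borate | [K+].F[B-](F)(F)/C=C/c1ccccc1 | starting material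
18 | (S,E)-3-methyl-5-phenylpent-4-enal (not isolated) | C[C@H](/C=C/c1ccccc1)CC=O | intermediate
19 | (S,E)-3-methyl-5-phenylpent-4-en-1-ol | C[C@H](/C=C/c1ccccc1)CCO | intermediate
20 | 5-{[(S,E)-3-methyl-5-phenylpent-4-en-1-yl]sulfanyl}-1-phenyl-1H-tetrazole | C[C@H](/C=C/c1ccccc1)CCSc1nnnn1-c1ccccc1 | intermediate
21 | 5-{[(S,E)-3-methyl-5-phenylpent-4-en-1-yl]sulfonyl}-1-phenyl-1H-tetrazole | C[C@H](/C=C/c1ccccc1)CCS(=O)(=O)c1nnnn1-c1ccccc1 | intermediate
22 | potassium salt of 21 deprotonated at the carbon next to sulfur (not isolated) | [K+].C[C@H](/C=C/c1ccccc1)C[CH-]S(=O)(=O)c1nnnn1-c1ccccc1 | intermediate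
23 | (3S,4S,6R,8R,9E,12S,13E)-1-(tert-butyldiphenylsilyloxy)-3,6-epidioxy-4,6,8,12-tetramethyl-14-phenyltetradeca-9,13-diene | C[C@H](/C=C/c1ccccc1)C/C=C/[C@H](C)C[C@]1(C)C[C@H](C)[C@H](CCO[Si](c2ccccc2)(c2ccccc2)C(C)(C)C)OO1 | intermediate
24 | (3S,4S,6R,8R,9E,12S,13E)-3,6-epidioxy-4,6,8,12-tetramethyl-14-phenyltetradeca-9,13-dien-1-ol | C[C@H](/C=C/c1ccccc1)C/C=C/[C@H](C)C[C@]1(C)C[C@H](C)[C@H](CCO)OO1 | intermediate
25 | (3S,4S,6R,8R,9E,12S,13E)-3,6-epidioxy-4,6,8,12-tetramethyl-14-phenyltetradeca-9,13-dienal (not isolated) | C[C@H](/C=C/c1ccccc1)C/C=C/[C@H](C)C[C@]1(C)C[C@H](C)[C@H](CC=O)OO1 | intermediate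
26 | (3S,4S,6R,8R,9E,12S,13E)-3,6-epidioxy-4,6,8,12-tetramethyl-14-phenyltetradeca-9,13-dienoic acid | C[C@H](/C=C/c1ccccc1)C/C=C/[C@H](C)C[C@]1(C)C[C@H](C)[C@H](CC(=O)O)OO1 | target

**Step count and risks**

Total: 15 steps. Longest linear sequence: 11 steps (steps 1, 2, 3, 5, 6, 7, 8, 9, 13, 14, 15, from 1 to 26).

Steps most likely to fail:

Step 6. The cisoid conformer needed for cycloaddition carries the C6 methyl inside, so ene hydroperoxidation at the allylic methyl and methylene hydrogens, and some dioxetane formation, may outrun ring closure. In addition no facial preference is expected, so half of the adduct is the unwanted diastereomer and the two may co-elute. The fallback leaves the singlet-oxygen manifold: diene 10 is oxygenated as its radical cation with ground-state dioxygen, using catalytic tris(4-bromophenyl)aminium hexachloroantimonate under O2 in CH2Cl2 at −78 °C. This is the known cation-radical chain oxygenation of alkylated 1,3-dienes to 1,2-dioxenes, which has no ene channel. It sets out from 10 and comes back to the route at 12, and no new compound arises (F0). Because ring closure is then stepwise, the cis relation of the arms would have to be confirmed, and the facial problem remains.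

Step 7. Hydrogen transfer to a trisubstituted ring alkene is slow relative to diimide disproportionation, so long exposure to acetic acid may erode the TBS ether. Discrimination between the two ring faces may also be incomplete, which would give the C4 epimer. The fallback replaces reagent-based hydrogen transfer by heterogeneous catalytic hydrogenation: H2 (1 atm) over PtO2 in ethyl acetate at 0 °C, followed closely and stopped at alkene consumption. This type of hydrogenation is known to saturate alkenes in hindered cyclic dialkyl peroxides before O–O hydrogenolysis sets in, and adsorption should occur through the same less encumbered face. It sets out from 12 and comes back at 13, and no new compound arises (F0).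

Step 13. The α-branched aldehyde may enolise and lose C8 integrity, the sulfonyl carbanion or residual amide base may fragment the peroxide at C3–H, and E selectivity may be incomplete. The fallback reverses the roles of the partners. Alcohol 14 is converted by Mitsunobu reaction (1-phenyl-1H-tetrazole-5-thiol, PPh3, diisopropyl azodicarboxylate) into (3S,4S,6S,8R)-1-(tert-butyldiphenylsilyloxy)-3,6-epidioxy-4,6,8-trimethyl-9-[(1-phenyl-1H-tetrazol-5-yl)sulfanyl]nonane F1. Oxidation with H2O2 and catalytic (NH4)6Mo7O24·4H2O, to which the dialkyl peroxide is inert, gives (3S,4S,6S,8R)-1-(tert-butyldiphenylsilyloxy)-3,6-epidioxy-4,6,8-trimethyl-9-[(1-phenyl-1H-tetrazol-5-yl)sulfonyl]nonane F2. Aldehyde 18 is isolated from step 10 by omitting the borohydride, premixed with F2 in DME at −60 °C, and KN(SiMe3)2 is added last (Barbier mode). The peroxide fragment then never carries an epimerisable aldehyde and free base never accumulates. This sequence sets out from 14 and comes back to the route at 23.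

**Further compounds**

F0 | step 6 | none | none
F0 | step 7 | none | none
F1 | step 13 | (3S,4S,6S,8R)-1-(tert-butyldiphenylsilyloxy)-3,6-epidioxy-4,6,8-trimethyl-9-[(1-phenyl-1H-tetrazol-5-yl)sulfanyl]nonane | S(C[C@H](C)C[C@]1(C)C[C@H](C)[C@H](CCO[Si](c2ccccc2)(c2ccccc2)C(C)(C)C)OO1)c1nnnn1-c1ccccc1
F2 | step 13 | (3S,4S,6S,8R)-1-(tert-butyldiphenylsilyloxy)-3,6-epidioxy-4,6,8-trimethyl-9-[(1-phenyl-1H-tetrazol-5-yl)sulfonyl]nonane | O=S(=O)(C[C@H](C)C[C@]1(C)C[C@H](C)[C@H](CCO[Si](c2ccccc2)(c2ccccc2)C(C)(C)C)OO1)c1nnnn1-c1ccccc1
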